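Leave the charges alone.

in all of them: solid substrate 0.69 M

| flask | coupling partner | remark | time |
|---|---|---|---|
| winter | 0.47 M | run made earlier |  |
| autumn | 1.8 M | run made earlier |  |
| alpha | 2.07 M |  | 40 h |
| gamma | 0.690 M |  | 40 h |

| run | time / h | double product / % | triple product / % |
|---|---|---|---|
| winter | 1.33 | 2 | 1 |
| winter | 4.00 | 1 | 2 |
| winter | 8.00 | 9 | 6 |
| winter | 10.0 | 5 | 7 |
| winter | 15.0 | 6 | 8 |
| winter | 20.0 | 6 | 9 |
| autumn | 3.00 | 6 | 7 |
| autumn | 6.00 | 3 | 15 |
| autumn | 10.0 | 8 | 21 |
| autumn | 12.0 | 9 | 22 |
| autumn | 15.0 | 10 | 21 |
| autumn | 20.0 | 8 | 20 |

(scatter of a reading: 2 percentage points)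

1. which of these holds the largest part of the solid substrate at the end of alpha (solid substrate / tetra adduct / triple product / double product / first product)
2. which of these holds the largest part of the solid substrate at the end of gamma (solid substrate / tetra adduct / triple product / double product / first product)
3. amount of double product at the end of alpha, in percent of the solid substrate charged

- the numbers in the tables scatter by 2 percentage points (one standard deviation)
- at the start none of the solid substrate is in solution
- a reading or a percentage of triple product counts all its forms, free or not

1. In the flasks: alpha and gamma both start with all the solid substrate undissolved. Alpha has 3.00 equivalents of coupling partner, gamma 1.00.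
2. What I read: double product goes flat in both earlier runs, though autumn has more coupling partner than winter. I call the mean of the last 4 readings of each run the plateau fraction, the share of the charge standing as double product once it stops rising (a steady-state hold-up): 7.62%, a reading with its scatter.
3. My reckoning: alpha keeps the solid charge of those runs, so I commit to 7.62% for n. I assume the plateau is a fixed amount in the liquid, so its fraction goes inversely with the solid charge. Neither run tests that.
4. The forecast: tetra adduct leads alpha, solid substrate leads gamma, n is 7%, below my figure, “perhaps lower as the feed and partner fade”.

    coupling partner + double product → triple product (k = 1.40 × 10⁻⁴ L mol⁻¹ s⁻¹)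
    solid substrate ⇌ starting material, rate k2*(cs2 - [starting material]) while solid is left; crystals form when [starting material] > cs2 (solubility = 34.0 mM, k = 0.00130 s⁻¹)
    starting material + coupling partner → first product (k = 2.60 × 10⁻⁴ L mol⁻¹ s⁻¹)
    coupling partner + first product → double product (k = 5.80 × 10⁻⁴ L mol⁻¹ s⁻¹)
    coupling partner + triple product → tetra adduct (k = 3.90 × 10⁻⁵ L mol⁻¹ s⁻¹)
    crystals ⇌ triple product, rate k6*(cs6 - [triple product]) while solid is left; crystals form when [triple product] > cs6 (solubility = 0.350 M, k = 0.110 s⁻¹)

5. The result: alpha ends with tetra adduct at 49.3%, gamma with solid substrate at 60.7%, and n is 8.62% against my 7.62%. In alpha, dissolving has 52% of its turnover up to the end behind it by 8.00 h and the step to double product 87% by 20.0 h, while coupling partner, the limiting reagent, falls to 1.5% of its own charge at 40.0 h. With the rest of alpha held, n has moved 5 points at 0.540 M or 1.64 M of solid substrate, and at 2.65 M of coupling partner.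
6. Second flask: alpha with 2.8 M of solid substrate. The plateau fraction scaled by the solid charges gives 1.88%; the computed n there is 2.12%.

The data stem from a simulated flask with made-up constants, noise included.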